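The dihydropyridine ring (C1, N, C3, C4, C4a, C8a) is traced back to the five-membered ring of an enantioenriched 2-methylindan-1-one. The feature used is that N sits between the aryl-bound, acyl-level C1 and the methyl-bearing stereocentre C3, so excising N leaves a ketone whose α-carbon already carries that methyl group. A Schmidt ring expansion inserts nitrogen into the carbonyl–CH(CH3) bond, and the stereocentre migrates to nitrogen with retention. The precursor is (S)-6-bromo-5,7-dimethoxy-2-methylindan-1-one, made by auxiliary-controlled alkylation and Friedel–Crafts closure. The lactam is then converted into the C1-methyl imine, and the C7 bromide takes up the naphthol unit by Negishi coupling.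

Key step: step 5

Assumption: the biaryl axis carries no stereodescriptor in the target, so it is treated as not configurationally defined and no atroposelective control is attempted.

Step 1
Reactants: 1 (4-bromo-3,5-dimethoxyphenyl)methanol
Product: 2 2-bromo-5-(bromomethyl)-1,3-dimethoxybenzene
Conditions: PBr3, CH2Cl2, 0 °C → rt
Reagents that add atoms: phosphorus tribromide, BrP(Br)Br
Why: Conversion of the benzylic alcohol into the bromide via the phosphite ester (SN2 displacement by bromide) should leave the aryl bromide and the methyl ethers untouched.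

Step 2
Reactants: 3 (R)-4-benzyl-3-propionyloxazolidin-2-one; 2 2-bromo-5-(bromomethyl)-1,3-dimethoxybenzene
Product: 5 (R)-4-benzyl-3-[(S)-3-(4-bromo-3,5-dimethoxyphenyl)-2-methylpropanoyl]oxazolidin-2-one, via sodium Z-enolate 4 (not isolated)
Conditions: NaN(SiMe3)2, THF, −78 °C; then 2, −78 → −20 °C
Reagents that add atoms: none
Why: Evans asymmetric alkylation, in which the chelated sodium Z-enolate 4 is benzylated on the face opposite the C4 benzyl group of the (R)-auxiliary, should set the new α-stereocentre as S.

Step 3
Reactants: 5 (R)-4-benzyl-3-[(S)-3-(4-bromo-3,5-dimethoxyphenyl)-2-methylpropanoyl]oxazolidin-2-one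
Product: 7 (S)-3-(4-bromo-3,5-dimethoxyphenyl)-2-methylpropanoic acid, via peroxy acid 6 (not isolated)
Conditions: LiOH, H2O2, THF/H2O, 0 °C; then aq Na2SO3; then aq HCl
Reagents that add atoms: hydrogen peroxide, OO
Why: Hydroperoxide cleavage of the N-acyloxazolidinone (attack at the exocyclic carbonyl, then sulfite reduction of peroxy acid 6) should free the acid without epimerization of the α-stereocentre.

Step 4
Reactants: 7 (S)-3-(4-bromo-3,5-dimethoxyphenyl)-2-methylpropanoic acid
Product: 9 (S)-6-bromo-5,7-dimethoxy-2-methylindan-1-one, via acid chloride 8 (not isolated)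
Conditions: (COCl)2, DMF (cat.), CH2Cl2, 0 °C → rt; then SnCl4, CH2Cl2, −20 → 0 °C
Reagents that add atoms: none
Why: Intramolecular Friedel–Crafts acylation at the ring position ortho to one methoxy group and para to the other closes the five-membered ketone ring, and the mild Lewis acid at low temperature should leave the enolizable C2 stereocentre and the methyl ethers intact.

Step 5
Reactants: 9 (S)-6-bromo-5,7-dimethoxy-2-methylindan-1-one
Product: 11 (S)-7-bromo-6,8-dimethoxy-3-methyl-3,4-dihydroisoquinolin-1(2H)-one, via azidohydrin 10 (not isolated)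
Conditions: NaN3 (1.5 equiv), MeSO3H, CH2Cl2, 0 °C → rt
Reagents that add atoms: sodium azide, [Na+].[N-]=[N+]=[N-]
Why: The protonated ketone adds HN3 to give azidohydrin 10, which (directly or after dehydration to the iminodiazonium ion) loses N2 while the C1–C2 bond migrates from carbon to nitrogen, and the water released captures the resulting imidoyl cation to give the lactam; this is the Schmidt reaction, with the conversion of 1-indanones into 3,4-dihydroisoquinolin-1(2H)-ones by NaN3/MeSO3H as the closest known case. No ring is closed by cyclization: the six-membered ring (C8a, C1, N, C3, C4, C4a) arises from the five-membered ketone ring by a 1,2-alkyl shift that places N between C1 and the former C2. No new stereocentre forms, and the migrating carbon keeps its configuration (suprafacial shift with retention), so (S)-C2 of the indanone should become (S)-C3 of the lactam. The step needs alkyl over aryl migration, which is the usual outcome for 1-indanones because aryl migration must pass through a strained bridged transition state on the five-membered ring, and the secondary C2 should migrate better still than the CH2 of the parent ketone. It also needs migration to outrun acid-catalysed enolization at C2, which the low temperature and the poorly basic, non-nucleophilic MeSO3H/CH2Cl2 medium should favour.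

Step 6
Reactants: 11 (S)-7-bromo-6,8-dimethoxy-3-methyl-3,4-dihydroisoquinolin-1(2H)-one
Product: 13 (S)-7-bromo-6,8-dimethoxy-1,3-dimethyl-3,4-dihydroisoquinoline, via imidoyl triflate 12 (not isolated)
Conditions: Tf2O, 2-fluoropyridine, CH2Cl2, −78 → 0 °C; then MeMgBr (excess), −78 → 0 °C
Reagents that add atoms: methylmagnesium bromide, C[Mg]Br
Why: Electrophilic amide activation (O-triflation to the cyclic imidoyl triflate 12) followed by addition–elimination of the methyl Grignard reagent at C1 should convert the secondary lactam into the ketimine without touching the aryl bromide or the C3 stereocentre, the ketimine being too unreactive for a second addition at low temperature.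

Step 7
Reactants: 14 2-methoxy-4-methylbenzoic acid
Product: 16 N,N-diethyl-2-methoxy-4-methylbenzamide, via acid chloride 15 (not isolated)
Conditions: (COCl)2, DMF (cat.), CH2Cl2, rt; then Et2NH (excess), 0 °C → rt
Reagents that add atoms: diethylamine, CCNCC
Why: Acyl chloride formation and aminolysis (Schotten–Baumann-type amide synthesis) install the diethylamide that serves first as directing group and later as the acylating carbon of the naphthol.

Step 8
Reactants: 16 N,N-diethyl-2-methoxy-4-methylbenzamide
Product: 19 2-allyl-N,N-diethyl-6-methoxy-4-methylbenzamide, via aryllithium 17 (not isolated), via arylmagnesium bromide 18 (not isolated)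
Conditions: s-BuLi, TMEDA, THF, −78 °C; MgBr2·OEt2, −78 °C; allyl bromide, −78 °C → rt
Reagents that add atoms: allyl bromide, C=CCBr
Why: Directed ortho metalation, in which the tertiary amide steers s-BuLi to the only free ortho position, followed by transmetalation to magnesium should allow clean allylation of the aryl nucleophile.

Step 9
Reactants: 19 2-allyl-N,N-diethyl-6-methoxy-4-methylbenzamide
Product: 20 8-methoxy-6-methylnaphthalen-1-ol
Conditions: LiN(i-Pr)2 (2.2 equiv), THF, −78 °C → rt; then aq HCl
Reagents that add atoms: none
Why: Anionic benzannulation of an o-allylbenzamide (deprotonation of the benzylic–allylic CH2, attack of the terminal allyl carbon on the amide carbonyl to close the six-membered ring, loss of diethylamide and tautomerization) should give the 1-naphthol with its hydroxyl peri to the methoxy group.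

Step 10
Reactants: 20 8-methoxy-6-methylnaphthalen-1-ol
Product: 21 8-methoxy-1-(methoxymethoxy)-6-methylnaphthalene
Conditions: NaH, MOMCl, DMF, 0 °C → rt
Reagents that add atoms: chloromethyl methyl ether, COCCl
Why: Williamson-type O-alkylation of the naphthoxide gives the methoxymethyl ether, which protects the phenol and acts as the directing group for the following metalation.

Step 11
Reactants: 21 8-methoxy-1-(methoxymethoxy)-6-methylnaphthalene; 13 (S)-7-bromo-6,8-dimethoxy-1,3-dimethyl-3,4-dihydroisoquinoline
Product: 24 (S)-7-[8-methoxy-1-(methoxymethoxy)-6-methylnaphthalen-2-yl]-6,8-dimethoxy-1,3-dimethyl-3,4-dihydroisoquinoline, via aryllithium 22 (not isolated), via arylzinc chloride 23 (not isolated)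
Conditions: n-BuLi, TMEDA, Et2O, 0 °C; ZnCl2, THF, 0 °C → rt; then 13, Pd(OAc)2 (cat.), RuPhos (cat.), THF, 70 °C
Reagents that add atoms: none
Why: MOM-directed ortho-lithiation at C2 of the naphthalene, transmetalation to zinc and Negishi cross-coupling with aryl bromide 13 should forge the tri-ortho-substituted biaryl bond, since the bulky dialkylbiarylphosphine on zerovalent palladium permits oxidative addition and reductive elimination at hindered centres and the arylzinc tolerates the imine.

Step 12
Reactants: 24 (S)-7-[8-methoxy-1-(methoxymethoxy)-6-methylnaphthalen-2-yl]-6,8-dimethoxy-1,3-dimethyl-3,4-dihydroisoquinoline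
Product: 25 2-[(S)-6,8-dimethoxy-1,3-dimethyl-3,4-dihydroisoquinolin-7-yl]-8-methoxy-6-methylnaphthalen-1-ol (target)
Conditions: HCl, MeOH, 40 °C; then aq NaHCO3
Reagents that add atoms: none
Why: Acid-catalysed acetal methanolysis should remove the MOM group while the imine is only protonated and returns as the free base on neutralization, the C3 stereocentre not being involved.

Compound list
1 | (4-bromo-3,5-dimethoxyphenyl)methanol | COc1cc(CO)cc(OC)c1Br | starting material
2 | 2-bromo-5-(bromomethyl)-1,3-dimethoxybenzene | COc1cc(CBr)cc(OC)c1Br | intermediate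
3 | (R)-4-benzyl-3-propionyloxazolidin-2-one | CCC(=O)N1[C@H](Cc2ccccc2)COC1=O | starting material
4 | sodium Z-enolate of 3 (formed in the flask) | C/C=C(\[O-])N1[C@H](Cc2ccccc2)COC1=O.[Na+] | intermediate
5 | (R)-4-benzyl-3-[(S)-3-(4-bromo-3,5-dimethoxyphenyl)-2-methylpropanoyl]oxazolidin-2-one | C[C@@H](Cc1cc(OC)c(Br)c(OC)c1)C(=O)N1[C@H](Cc2ccccc2)COC1=O | intermediate
6 | (S)-3-(4-bromo-3,5-dimethoxyphenyl)-2-methylpropaneperoxoic acid (formed in the flask) | C[C@@H](Cc1cc(OC)c(Br)c(OC)c1)C(=O)OO | intermediate
7 | (S)-3-(4-bromo-3,5-dimethoxyphenyl)-2-methylpropanoic acid | C[C@@H](Cc1cc(OC)c(Br)c(OC)c1)C(=O)O | intermediate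
8 | (S)-3-(4-bromo-3,5-dimethoxyphenyl)-2-methylpropanoyl chloride (formed in the flask) | C[C@@H](Cc1cc(OC)c(Br)c(OC)c1)C(=O)Cl | intermediate
9 | (S)-6-bromo-5,7-dimethoxy-2-methylindan-1-one | COc1cc2c(c(OC)c1Br)C(=O)[C@@H](C)C2 | intermediate
10 | (2S)-1-azido-6-bromo-5,7-dimethoxy-2-methylindan-1-ol, azidohydrin (formed in the flask) | COc1cc2c(c(OC)c1Br)C(O)(N=[N+]=[N-])[C@@H](C)C2 | intermediate
11 | (S)-7-bromo-6,8-dimethoxy-3-methyl-3,4-dihydroisoquinolin-1(2H)-one | COc1cc2c(c(OC)c1Br)C(=O)N[C@@H](C)C2 | intermediate
12 | (S)-7-bromo-6,8-dimethoxy-3-methyl-3,4-dihydroisoquinolin-1-yl trifluoromethanesulfonate (formed in the flask) | COc1cc2c(c(OC)c1Br)C(OS(=O)(=O)C(F)(F)F)=N[C@@H](C)C2 | intermediate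
13 | (S)-7-bromo-6,8-dimethoxy-1,3-dimethyl-3,4-dihydroisoquinoline | COc1cc2c(c(OC)c1Br)C(C)=N[C@@H](C)C2 | intermediate
14 | 2-methoxy-4-methylbenzoic acid | COc1cc(C)ccc1C(=O)O | starting material
15 | 2-methoxy-4-methylbenzoyl chloride (formed in the flask) | COc1cc(C)ccc1C(=O)Cl | intermediate
16 | N,N-diethyl-2-methoxy-4-methylbenzamide | CCN(CC)C(=O)c1ccc(C)cc1OC | intermediate
17 | [2-(diethylcarbamoyl)-3-methoxy-5-methylphenyl]lithium (formed in the flask) | CCN(CC)C(=O)c1c([Li])cc(C)cc1OC | intermediate
18 | [2-(diethylcarbamoyl)-3-methoxy-5-methylphenyl]magnesium bromide (formed in the flask) | CCN(CC)C(=O)c1c([Mg]Br)cc(C)cc1OC | intermediate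
19 | 2-allyl-N,N-diethyl-6-methoxy-4-methylbenzamide | CCN(CC)C(=O)c1c(CC=C)cc(C)cc1OC | intermediate
20 | 8-methoxy-6-methylnaphthalen-1-ol | COc1cc(C)cc2cccc(O)c12 | intermediate
21 | 8-methoxy-1-(methoxymethoxy)-6-methylnaphthalene | COCOc1cccc2cc(C)cc(OC)c12 | intermediate
22 | [8-methoxy-1-(methoxymethoxy)-6-methylnaphthalen-2-yl]lithium (formed in the flask) | COCOc1c([Li])ccc2cc(C)cc(OC)c12 | intermediate
23 | [8-methoxy-1-(methoxymethoxy)-6-methylnaphthalen-2-yl]zinc chloride (formed in the flask) | COCOc1c([Zn]Cl)ccc2cc(C)cc(OC)c12 | intermediate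
24 | (S)-7-[8-methoxy-1-(methoxymethoxy)-6-methylnaphthalen-2-yl]-6,8-dimethoxy-1,3-dimethyl-3,4-dihydroisoquinoline | COc1cc2c(c(OC)c1-c1ccc3cc(C)cc(OC)c3c1OCOC)C(C)=N[C@@H](C)C2 | intermediate
25 | 2-[(S)-6,8-dimethoxy-1,3-dimethyl-3,4-dihydroisoquinolin-7-yl]-8-methoxy-6-methylnaphthalen-1-ol | COc1cc2c(c(OC)c1-c1ccc3cc(C)cc(OC)c3c1O)C(C)=N[C@@H](C)C2 | target

Total step count: 12. Longest linear sequence: 8 steps (steps 1, 2, 3, 4, 5, 6, 11, 12); the naphthalene arm (steps 7–10) joins at step 11.

Steps most likely to fail

Step 5. Aryl migration may compete with alkyl migration, since the peri methoxy group may bias the geometry of the iminodiazonium ion toward the isomeric quinolinone. Acid-catalysed enolization at C2 may erode the enantiomeric purity before the shift, and excess azide may capture the imidoyl cation as a tetrazole. The fallback keeps nitrogen insertion into the five-membered ring but moves the stereochemical decision to a later catalytic step; it sets out from 9 and returns at 13. MeMgBr in THF should add to 9 to give (2S)-6-bromo-5,7-dimethoxy-1,2-dimethylindan-1-ol F1, and TsOH in toluene should dehydrate F1 to 5-bromo-4,6-dimethoxy-2,3-dimethyl-1H-indene F2. Oxidative nitrogen-atom insertion into the ring double bond of F2 (PhI(OCOCF3)2, H2NCO2NH4, MeOH, rt) should expand the ring to 7-bromo-6,8-dimethoxy-1,3-dimethylisoquinoline F3. Asymmetric hydrogenation of F3 ([Ir(cod)Cl]2, a chiral bisphosphine whose enantiomer is chosen by screening for the 3S series, a halogen activator, H2) should give the cis-configured (1R,3S)-7-bromo-6,8-dimethoxy-1,3-dimethyl-1,2,3,4-tetrahydroisoquinoline F4. N-Chlorination of F4 with N-chlorosuccinimide should give (1R,3S)-7-bromo-2-chloro-6,8-dimethoxy-1,3-dimethyl-1,2,3,4-tetrahydroisoquinoline F5, and KOH in EtOH should eliminate HCl from F5 toward the benzylic C1 to deliver 13.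

Step 6. Activation of the lactam flanked by the peri methoxy group may be incomplete or may occur at nitrogen, and the Grignard reagent may act as a base, so that lactam is returned after work-up. The fallback separates activation from carbon–carbon bond formation and uses a catalysed cross-coupling; it sets out from 11 and returns at 13. POCl3 in toluene at 90 °C should give (S)-7-bromo-1-chloro-6,8-dimethoxy-3-methyl-3,4-dihydroisoquinoline F6. Iron-catalysed Kumada coupling of F6 with MeMgBr (Fe(acac)3 cat., THF/NMP, 0 °C) should give 13, the electron-rich hindered aryl bromide being unreactive under these conditions.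

Step 11. Transmetalation and reductive elimination at the doubly ortho-substituted aryl palladium species may be slow, so that protodezincation of the naphthyl nucleophile and reduction of the bromide take over. The fallback replaces the zinc reagent made in the flask by an isolable boron partner; it sets out from 21 and returns at 24. Lithiation of 21 (n-BuLi, TMEDA) and a quench with 2-isopropoxy-4,4,5,5-tetramethyl-1,3,2-dioxaborolane should give 2-[8-methoxy-1-(methoxymethoxy)-6-methylnaphthalen-2-yl]-4,4,5,5-tetramethyl-1,3,2-dioxaborolane F7. After purification, Suzuki–Miyaura coupling of F7 with 13 (Pd(OAc)2, SPhos, K3PO4, toluene/H2O, 100 °C) should give 24.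

Further compounds
F1 | step 5 | (2S)-6-bromo-5,7-dimethoxy-1,2-dimethylindan-1-ol | COc1cc2c(c(OC)c1Br)C(C)(O)[C@@H](C)C2
F2 | step 5 | 5-bromo-4,6-dimethoxy-2,3-dimethyl-1H-indene | COc1cc2c(c(OC)c1Br)C(C)=C(C)C2
F3 | step 5 | 7-bromo-6,8-dimethoxy-1,3-dimethylisoquinoline | COc1cc2cc(C)nc(C)c2c(OC)c1Br
F4 | step 5 | (1R,3S)-7-bromo-6,8-dimethoxy-1,3-dimethyl-1,2,3,4-tetrahydroisoquinoline | COc1cc2c(c(OC)c1Br)[C@@H](C)N[C@@H](C)C2
F5 | step 5 | (1R,3S)-7-bromo-2-chloro-6,8-dimethoxy-1,3-dimethyl-1,2,3,4-tetrahydroisoquinoline | COc1cc2c(c(OC)c1Br)[C@@H](C)N(Cl)[C@@H](C)C2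
F6 | step 6 | (S)-7-bromo-1-chloro-6,8-dimethoxy-3-methyl-3,4-dihydroisoquinoline | COc1cc2c(c(OC)c1Br)C(Cl)=N[C@@H](C)C2
F7 | step 11 | 2-[8-methoxy-1-(methoxymethoxy)-6-methylnaphthalen-2-yl]-4,4,5,5-tetramethyl-1,3,2-dioxaborolane | COCOc1c(B2OC(C)(C)C(C)(C)O2)ccc2cc(C)cc(OC)c12
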